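You can read one ratio straight from these flasks: the E gained per minute, divided by the mean X standing in that interval. Here X is the part of the J charged that is neither J nor E. Call the ratio k, the first-order constant of X going to E.

| flask | J | Q | temperature | remark | time |
|---|---|---|---|---|---|
| Sunday's | 0.23 M | 150 mM (held) | 20 °C | run made earlier |  |
| Friday's | 0.52 M | 150 mM (held) | 40 °C | run made earlier |  |
| zeta | 0.35 M | 150 mM (held) | 40 °C |  | 8.0 min |
| beta | 0.35 M | 150 mM (held) | 55 °C |  | 8.0 min |
| gamma | 0.35 M | 150 mM (held) | 25 °C |  | 8.0 min |

- Sunday's (time / min: E / %, J / %): 2.00: 0, 81.6; 2.50: 1.0, 75.4; 5.00: 1.6, 49.7; 8.00: 0, 25.5; 15.0: 5.1, 3.1; 20.0: 8.5, 0.9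
- Friday's (time / min: E / %, J / %): 1.33: 0, 82.4; 2.50: 1.1, 65.5; 4.00: 3.5, 43.6; 5.00: 6.5, 32.3; 6.00: 10.1, 21.0; 8.00: 14.2, 7.2

(scatter of a reading: 1 percentage point)

- the best flask by amount of E, in percent of the J charged; "all alike" if 1.5 percentage points covers them all (zeta / beta / gamma / all alike)
- amount of E at the end, in percent of the J charged, zeta
- amount of E at the end, in percent of the J charged, beta
- amount of E at the end, in percent of the J charged, gamma

- at the start none of Q is in solution

Which number has to be known well? Take J first. X cannot pass the charge, so for a given k the E at time t stays under the ceiling 1 − exp(−kt), reached with the whole charge turned to X at once. The amount of J and its speed move E below that ceiling. The temperature moves the ceiling itself, through k. So k comes next.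

Friday's run from 5.00 min to 8.00 min gives k = 0.0367 min⁻¹. From 2.50 min to 5.00 min it reads 0.0457 min⁻¹, which is close, given a scatter of 1 percentage point. In the later interval of Friday's run J loses 25 points while E gains 7.7 points, so there X to E is the rate-limiting step.

Sunday's run from 5.00 min to 20.0 min gives 0.00660 min⁻¹, on a gain of 6.9 points. Between 20 °C and 40 °C, in two runs that also differ in J, the reading of k grows by a factor of 5.56. Zeta's ceiling, 25.5 %, is a factor of 1.79 above Friday's E at the same time, a smaller factor than the one on k, so I take k as the number to know well.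

My own reckoning keeps the same factor per degree up to 55 °C. That gives 0.133 min⁻¹ for beta, with a ceiling of 65.5 %.

The forecast names beta, with 15 % for zeta, 44 % for beta and 2.2 % for gamma. It reasons: “Hottest wins unless an unseen loss appears.” Its constant for beta is about 0.11, against my 0.133 min⁻¹.

The best flask is beta, with 63.1 %, against zeta's 17.6 % and gamma's 2.61 %, but the forecast's beta stands 19 points low. At 8.00 min beta still holds 36.9 % as X. The same ratio, taken in beta from 4.00 min to 8.00 min, gives 0.195 min⁻¹, higher than the 0.133 min⁻¹ I carried up to beta.

    J + D → X + L (k = 2.50 M⁻¹ min⁻¹, Ea = 53.0 kJ mol⁻¹)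
    X → E (k = 0.00770 min⁻¹, Ea = 86.0 kJ mol⁻¹)
    Q ⇌ D, rate k3*(csat - [D]) (kL = 0.700 min⁻¹)
    (constants at 25 °C)

Now read zeta later, at 20 min. Zeta's 80.0 % of X at 8.00 min, shrinking with 0.0367 min⁻¹, leaves E near 48.5 %. The computed flask gives 49.3 %.

The readings are calculated from invented constants; the scatter is artificial.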